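**Plan**

1. Retrosynthesis: the four MOM ethers come off last. Ring C of the flavanone (O1, C2, C3, C4, C4a, C8a) is then cut at O1–C8a and at C4–C4a in one stroke. This leaves a ring A aryne (C4a≡C8a, OMOM at C5 and C7, prenyl at C8) and a ring B β-silyloxy ester that already holds O1, C2, C3 and C4.
2. Enabling feature: ring A is a phloroglucinol-type ring whose C5 oxygen sits next to C4a. It polarises the C4a≡C8a aryne so that O1 adds at C8a and the carbanion appears at C4a, from where it closes a six-membered ring onto the ester carbon C4 that lies 1,3 to O1.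
3. Forward, ring A: resorcinol is carried to the aryne precursor by C–H borylation/oxidation, two carbamate-directed metalations (SiMe3, then prenyl) and triflation.
4. Forward, ring B: methyl 5-bromo-2,4-dihydroxybenzoate gives the 1,1-dimethylallyl group by α-arylation and Wittig reaction, then the β-keto ester by Claisen condensation. Ring C arises in the last step but one.
5. Stereochemistry: the only stereocentre, C2, is set as the (S)-carbinol by asymmetric transfer hydrogenation of the β-keto ester, and its C–O bond is never broken afterwards.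

Key step: step 14

Assumption: methyl 5-bromo-2,4-dihydroxybenzoate is taken as a purchasable compound. All phenols are carried as MOM ethers, which tolerate organolithiums and fluoride.

**Route**

Step 1
Reactants: 1 resorcinol
Product: 2 1,3-bis(methoxymethoxy)benzene
Conditions: NaH, MOMCl, DMF, 0 °C to rt
Reagents that add atoms: chloromethyl methyl ether, COCCl
Why: Williamson-type O-alkylation of the sodium phenoxides gives acetals that are stable to organolithiums, fluoride and base and can be removed together at the end.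

Step 2
Reactants: 2 1,3-bis(methoxymethoxy)benzene
Product: 4 3,5-bis(methoxymethoxy)phenol, via arylboronate 3 (not isolated)
Conditions: B2pin2, [Ir(OMe)(cod)]2 (cat.), 4,4'-di-tert-butyl-2,2'-bipyridine, THF, 80 °C; then aq NaOH, H2O2, 0 °C to rt
Reagents that add atoms: hydrogen peroxide, OO (oxygen of 4); bis(pinacolato)diboron, CC1(C)OB(OC1(C)C)B1OC(C)(C)C(C)(C)O1 (boron group of 3)
Why: Iridium-catalysed C–H borylation is sterically governed and should take only the C–H that has no ortho substituent, and oxidation of boronate 3 then gives a phenol oxygen that is distinct from the two MOM-protected ones.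

Step 3
Reactants: 4 3,5-bis(methoxymethoxy)phenol
Product: 5 3,5-bis(methoxymethoxy)phenyl N,N-diethylcarbamate
Conditions: NaH, ClCONEt2, THF, 0 °C to rt
Reagents that add atoms: N,N-diethylcarbamoyl chloride, CCN(CC)C(=O)Cl
Why: O-Acylation of the sodium phenoxide installs the strongest oxygen-based directing group for the two metalations that follow.

Step 4
Reactants: 5 3,5-bis(methoxymethoxy)phenyl N,N-diethylcarbamate
Product: 7 3,5-bis(methoxymethoxy)-2-(trimethylsilyl)phenyl N,N-diethylcarbamate, via aryllithium 6 (not isolated)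
Conditions: s-BuLi, TMEDA, THF, −78 °C; Me3SiCl, −78 °C to rt
Reagents that add atoms: chlorotrimethylsilane, C[Si](C)(C)Cl
Why: Directed ortho-metalation, in which the carbamate and the neighbouring OMOM group act together so that the proton between them should be removed in preference to the one between the two OMOM groups, followed by C-silylation of 6.

Step 5
Reactants: 7 3,5-bis(methoxymethoxy)-2-(trimethylsilyl)phenyl N,N-diethylcarbamate
Product: 9 3,5-bis(methoxymethoxy)-2-(3-methylbut-2-en-1-yl)-6-(trimethylsilyl)phenyl N,N-diethylcarbamate, via aryllithium 8 (not isolated)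
Conditions: s-BuLi, TMEDA, THF, −78 °C; CuBr·SMe2 (cat.), prenyl bromide, −78 to −40 °C
Reagents that add atoms: 1-bromo-3-methylbut-2-ene, CC(C)=CCBr
Why: A second directed ortho-metalation takes the only remaining carbamate-flanked proton (the silyl group blocks the other site), and copper-catalysed allylation of aryllithium 8 should give the linear SN2 prenyl arene.

Step 6
Reactants: 9 3,5-bis(methoxymethoxy)-2-(3-methylbut-2-en-1-yl)-6-(trimethylsilyl)phenyl N,N-diethylcarbamate
Product: 10 3,5-bis(methoxymethoxy)-2-(3-methylbut-2-en-1-yl)-6-(trimethylsilyl)phenol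
Conditions: LiAlH4, THF, 0 °C to reflux; aq potassium sodium tartrate work-up
Reagents that add atoms: none
Why: Hydride reduction of the aryl carbamate should free the hindered phenol under non-acidic conditions that leave the MOM ethers, the alkene and the electron-rich C–Si bond untouched.

Step 7
Reactants: 10 3,5-bis(methoxymethoxy)-2-(3-methylbut-2-en-1-yl)-6-(trimethylsilyl)phenol
Product: 11 3,5-bis(methoxymethoxy)-2-(3-methylbut-2-en-1-yl)-6-(trimethylsilyl)phenyl trifluoromethanesulfonate
Conditions: n-BuLi, Et2O, −78 °C; Tf2O, −78 to 0 °C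
Reagents that add atoms: trifluoromethanesulfonic anhydride, O=S(=O)(OS(=O)(=O)C(F)(F)F)C(F)(F)F
Why: O-Sulfonylation of the lithium phenoxide gives the 2-silylaryl triflate, the standard fluoride-triggered aryne precursor, with silicon at C4a and the leaving group at C8a.

Step 8
Reactants: 12 methyl 5-bromo-2,4-dihydroxybenzoate
Product: 13 methyl 5-bromo-2,4-bis(methoxymethoxy)benzoate
Conditions: NaH, MOMCl, DMF, 0 °C to rt
Reagents that add atoms: chloromethyl methyl ether, COCCl
Why: Williamson-type O-alkylation of both phenoxides, including the hydrogen-bonded one next to the ester, gives the bis-acetal.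

Step 9
Reactants: 13 methyl 5-bromo-2,4-bis(methoxymethoxy)benzoate
Product: 14 methyl 2,4-bis(methoxymethoxy)-5-(2-methyl-1-oxopropan-2-yl)benzoate
Conditions: isobutyraldehyde (excess), Pd(OAc)2 (cat.), rac-BINAP, Cs2CO3, 1,4-dioxane, 80 °C
Reagents that add atoms: isobutyraldehyde, CC(C)C=O
Why: Palladium-catalysed α-arylation of an α-branched aldehyde (oxidative addition of the aryl bromide to zerovalent palladium, enolate binding, reductive elimination) should build the quaternary benzylic carbon, and the product has no α-hydrogen left to react further.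

Step 10
Reactants: 14 methyl 2,4-bis(methoxymethoxy)-5-(2-methyl-1-oxopropan-2-yl)benzoate
Product: 15 methyl 2,4-bis(methoxymethoxy)-5-(2-methylbut-3-en-2-yl)benzoate
Conditions: Ph3PCH3Br, NaN(SiMe3)2, THF, 0 °C; then 14, −78 to 0 °C
Reagents that add atoms: methyltriphenylphosphonium bromide, C[P+](c1ccccc1)(c1ccccc1)c1ccccc1.[Br-]
Why: Wittig methylenation, in which the unstabilised ylide should add to the aldehyde far faster than to the aryl ester and turns the formyl group into the vinyl group of the 1,1-dimethylallyl unit.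

Step 11
Reactants: 15 methyl 2,4-bis(methoxymethoxy)-5-(2-methylbut-3-en-2-yl)benzoate
Product: 16 methyl 3-[2,4-bis(methoxymethoxy)-5-(2-methylbut-3-en-2-yl)phenyl]-3-oxopropanoate
Conditions: MeOAc, LiN(SiMe3)2 (excess), THF, −78 to −20 °C; aq NH4Cl
Reagents that add atoms: methyl acetate, COC(C)=O
Why: Crossed Claisen condensation, in which the lithium enolate of methyl acetate is acylated by the benzoate and deprotonation of the β-keto ester by the excess base drives the equilibrium.

Step 12
Reactants: 16 methyl 3-[2,4-bis(methoxymethoxy)-5-(2-methylbut-3-en-2-yl)phenyl]-3-oxopropanoate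
Product: 17 methyl (3S)-3-[2,4-bis(methoxymethoxy)-5-(2-methylbut-3-en-2-yl)phenyl]-3-hydroxypropanoate
Conditions: RuCl(p-cymene)[(S,S)-TsDPEN] (cat.), HCO2Na, H2O/MeOH, 40 °C
Reagents that add atoms: none
Why: Asymmetric transfer hydrogenation by outer-sphere hydride/proton transfer is selective for the ketone over the ester and the alkene, and the (S,S)-ligand should give the (S)-carbinol by the facial preference established for aryl ketones, which sets the centre that becomes C2.

Step 13
Reactants: 17 methyl (3S)-3-[2,4-bis(methoxymethoxy)-5-(2-methylbut-3-en-2-yl)phenyl]-3-hydroxypropanoate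
Product: 18 methyl (3S)-3-[2,4-bis(methoxymethoxy)-5-(2-methylbut-3-en-2-yl)phenyl]-3-[(trimethylsilyl)oxy]propanoate
Conditions: N-(trimethylsilyl)imidazole, CH2Cl2, rt; filtration through basic alumina
Reagents that add atoms: N-(trimethylsilyl)imidazole, C[Si](C)(C)n1ccnc1
Why: Neutral O-silylation gives a trimethylsilyl ether that serves as a proton-free, fluoride-releasable form of the alkoxide for step 14.

Step 14
Reactants: 11 3,5-bis(methoxymethoxy)-2-(3-methylbut-2-en-1-yl)-6-(trimethylsilyl)phenyl trifluoromethanesulfonate; 18 methyl (3S)-3-[2,4-bis(methoxymethoxy)-5-(2-methylbut-3-en-2-yl)phenyl]-3-[(trimethylsilyl)oxy]propanoate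
Product: 21 (2S)-2-[2,4-bis(methoxymethoxy)-5-(2-methylbut-3-en-2-yl)phenyl]-5,7-bis(methoxymethoxy)-8-(3-methylbut-2-en-1-yl)-2,3-dihydro-4H-chromen-4-one, via aryne 19 (not isolated), via alkoxide 20 (not isolated)
Conditions: KF, 18-crown-6, THF, 0 °C to rt (fluoride added in portions to 11 and 18); pH 7 buffer quench at 0 °C
Reagents that add atoms: none
Why: Proposed new method: fluoride removes the C-silyl group of 11 to give aryne 19 and the O-silyl group of 18 to give alkoxide 20 in an aprotic medium; 20 adds to C8a of 19, the aryl anion left at C4a attacks the methyl ester of the same molecule, and the methoxide that leaves is silylated by a further molecule of 18, which frees the next alkoxide. The closest known reaction type is the aryne annulation of methyl salicylates to xanthones (phenoxide addition, then acyl capture of the aryl anion), here extended from a phenoxide to an aliphatic β-alkoxy ester. Ring C is closed by an intermolecular O-arylation followed by a 6-exo-trig acyl substitution. No stereocentre is created: C2 comes from 18 with retention because its C–O bond is not touched, and the short, near-neutral, low-temperature regime is chosen to spare the base-labile flavanone. The step needs regioselective addition to the unsymmetrical aryne, which the inductively withdrawing C5 OMOM group next to C4a should secure by directing the nucleophile to the distal C8a and stabilising the C4a anion. It also needs acylation to outrun protonation of the aryl anion, which the silyl-masked, proton-free alkoxide should secure.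

Step 15
Reactants: 21 (2S)-2-[2,4-bis(methoxymethoxy)-5-(2-methylbut-3-en-2-yl)phenyl]-5,7-bis(methoxymethoxy)-8-(3-methylbut-2-en-1-yl)-2,3-dihydro-4H-chromen-4-one
Product: 22 (2S)-2-[2,4-dihydroxy-5-(2-methylbut-3-en-2-yl)phenyl]-5,7-dihydroxy-8-(3-methylbut-2-en-1-yl)-2,3-dihydro-4H-chromen-4-one
Conditions: 3 M aq HCl, MeOH, 40 °C
Reagents that add atoms: none
Why: Acid-catalysed solvolysis of the four aryl MOM acetals (transacetalisation to methanol) should release the phenols under conditions mild enough to leave the C2–O1 bond and both alkenes alone.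

**Compound list**

1 | resorcinol (benzene-1,3-diol) | Oc1cccc(O)c1 | starting material
2 | 1,3-bis(methoxymethoxy)benzene | COCOc1cccc(OCOC)c1 | intermediate
3 | 2-[3,5-bis(methoxymethoxy)phenyl]-4,4,5,5-tetramethyl-1,3,2-dioxaborolane (not isolated) | COCOc1cc(OCOC)cc(B2OC(C)(C)C(C)(C)O2)c1 | intermediate
4 | 3,5-bis(methoxymethoxy)phenol | COCOc1cc(O)cc(OCOC)c1 | intermediate
5 | 3,5-bis(methoxymethoxy)phenyl N,N-diethylcarbamate | CCN(CC)C(=O)Oc1cc(OCOC)cc(OCOC)c1 | intermediate
6 | [2-(diethylcarbamoyloxy)-4,6-bis(methoxymethoxy)phenyl]lithium (not isolated) | CCN(CC)C(=O)Oc1cc(OCOC)cc(OCOC)c1[Li] | intermediate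
7 | 3,5-bis(methoxymethoxy)-2-(trimethylsilyl)phenyl N,N-diethylcarbamate | CCN(CC)C(=O)Oc1cc(OCOC)cc(OCOC)c1[Si](C)(C)C | intermediate
8 | [2-(diethylcarbamoyloxy)-4,6-bis(methoxymethoxy)-3-(trimethylsilyl)phenyl]lithium (not isolated) | CCN(CC)C(=O)Oc1c([Li])c(OCOC)cc(OCOC)c1[Si](C)(C)C | intermediate
9 | 3,5-bis(methoxymethoxy)-2-(3-methylbut-2-en-1-yl)-6-(trimethylsilyl)phenyl N,N-diethylcarbamate | CCN(CC)C(=O)Oc1c(CC=C(C)C)c(OCOC)cc(OCOC)c1[Si](C)(C)C | intermediate
10 | 3,5-bis(methoxymethoxy)-2-(3-methylbut-2-en-1-yl)-6-(trimethylsilyl)phenol | CC(C)=CCc1c(O)c([Si](C)(C)C)c(OCOC)cc1OCOC | intermediate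
11 | 3,5-bis(methoxymethoxy)-2-(3-methylbut-2-en-1-yl)-6-(trimethylsilyl)phenyl trifluoromethanesulfonate | CC(C)=CCc1c(OS(=O)(=O)C(F)(F)F)c([Si](C)(C)C)c(OCOC)cc1OCOC | intermediate
12 | methyl 5-bromo-2,4-dihydroxybenzoate | COC(=O)c1cc(Br)c(O)cc1O | starting material
13 | methyl 5-bromo-2,4-bis(methoxymethoxy)benzoate | COC(=O)c1cc(Br)c(OCOC)cc1OCOC | intermediate
14 | methyl 2,4-bis(methoxymethoxy)-5-(2-methyl-1-oxopropan-2-yl)benzoate | COC(=O)c1cc(C(C)(C)C=O)c(OCOC)cc1OCOC | intermediate
15 | methyl 2,4-bis(methoxymethoxy)-5-(2-methylbut-3-en-2-yl)benzoate | COC(=O)c1cc(C(C)(C)C=C)c(OCOC)cc1OCOC | intermediate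
16 | methyl 3-[2,4-bis(methoxymethoxy)-5-(2-methylbut-3-en-2-yl)phenyl]-3-oxopropanoate | COC(=O)CC(=O)c1cc(C(C)(C)C=C)c(OCOC)cc1OCOC | intermediate
17 | methyl (3S)-3-[2,4-bis(methoxymethoxy)-5-(2-methylbut-3-en-2-yl)phenyl]-3-hydroxypropanoate | COC(=O)C[C@H](O)c1cc(C(C)(C)C=C)c(OCOC)cc1OCOC | intermediate
18 | methyl (3S)-3-[2,4-bis(methoxymethoxy)-5-(2-methylbut-3-en-2-yl)phenyl]-3-[(trimethylsilyl)oxy]propanoate | COC(=O)C[C@H](O[Si](C)(C)C)c1cc(C(C)(C)C=C)c(OCOC)cc1OCOC | intermediate
19 | 3,5-bis(methoxymethoxy)-6-(3-methylbut-2-en-1-yl)benzyne (not isolated) | CC(C)=CCC1=C(OCOC)C=C(OCOC)C#C1 | intermediate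
20 | potassium (1S)-1-[2,4-bis(methoxymethoxy)-5-(2-methylbut-3-en-2-yl)phenyl]-3-methoxy-3-oxopropan-1-olate (not isolated) | COC(=O)C[C@H]([O-])c1cc(C(C)(C)C=C)c(OCOC)cc1OCOC.[K+] | intermediate
21 | (2S)-2-[2,4-bis(methoxymethoxy)-5-(2-methylbut-3-en-2-yl)phenyl]-5,7-bis(methoxymethoxy)-8-(3-methylbut-2-en-1-yl)-2,3-dihydro-4H-chromen-4-one | C=CC(C)(C)c1cc([C@@H]2CC(=O)c3c(OCOC)cc(OCOC)c(CC=C(C)C)c3O2)c(OCOC)cc1OCOC | intermediate
22 | (2S)-2-[2,4-dihydroxy-5-(2-methylbut-3-en-2-yl)phenyl]-5,7-dihydroxy-8-(3-methylbut-2-en-1-yl)-2,3-dihydro-4H-chromen-4-one (AChE-IN-17) | C=CC(C)(C)c1cc([C@@H]2CC(=O)c3c(O)cc(O)c(CC=C(C)C)c3O2)c(O)cc1O | target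

**Step count**

Total steps: 15. Longest linear sequence: 9 steps (steps 1 to 7, then 14 and 15). The ring B branch (steps 8 to 13) joins at step 14.

**Steps most likely to fail, with fallbacks**

Step 14 (the proposed new method). Several processes may defeat it:
- the freed alkoxide may fragment by retro-aldol cleavage or eliminate to the cinnamate before it meets the aryne;
- the aryl anion at C4a may be quenched before it acylates;
- the flavanone may lose its C2 configuration by base-induced ring opening and reclosure.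

The fallback uses known aryne chemistry and a resolution, and sets out from 17. Mesylation (MsCl, Et3N, CH2Cl2, 0 °C) should give methyl (3S)-3-[2,4-bis(methoxymethoxy)-5-(2-methylbut-3-en-2-yl)phenyl]-3-(methylsulfonyloxy)propanoate F1. DBU should eliminate it to methyl (E)-3-[2,4-bis(methoxymethoxy)-5-(2-methylbut-3-en-2-yl)phenyl]prop-2-enoate F2, and LiOH (THF/H2O) should give (E)-3-[2,4-bis(methoxymethoxy)-5-(2-methylbut-3-en-2-yl)phenyl]prop-2-enoic acid F3. The carboxylate of F3 and aryne precursor 11 (CsF, THF, sealed tube, heat) should react by the known insertion of an aryne into the C–O bond of a carboxylic acid: O-arylation at C8a by the small carboxylate oxygen, then acyl transfer to C4a. The product should be the 2'-hydroxychalcone (E)-3-[2,4-bis(methoxymethoxy)-5-(2-methylbut-3-en-2-yl)phenyl]-1-[2-hydroxy-4,6-bis(methoxymethoxy)-3-(3-methylbut-2-en-1-yl)phenyl]prop-2-en-1-one F4. Oxa-Michael closure (NaOAc, EtOH, reflux) should give the racemic protected flavanone rac-2-[2,4-bis(methoxymethoxy)-5-(2-methylbut-3-en-2-yl)phenyl]-5,7-bis(methoxymethoxy)-8-(3-methylbut-2-en-1-yl)-2,3-dihydro-4H-chromen-4-one F5. Preparative chromatography on a chiral stationary phase returns the route at 21.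

Step 9. Oxidative addition and reductive elimination may be slow at the electron-rich, ortho-alkoxy aryl bromide, and isobutyraldehyde may be lost by aldol self-addition before it is arylated. The fallback sets out from 13. A γ-selective Suzuki–Miyaura coupling with 3-methylbut-2-en-1-ylboronic acid pinacol ester (Pd(OAc)2, a bulky biaryl dialkylphosphine chosen for γ-selectivity, aq K3PO4, THF, 40 °C) should transfer the allyl group with transposition. This gives the 1,1-dimethylallyl arene directly, so the route is re-entered at 15 and step 10 is not needed; no new compound arises (F0).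

Step 15. Acid may cyclise the C8 prenyl group onto the C7 phenol, or the 1,1-dimethylallyl group onto the C4' phenol. Acid may also open the benzylic C2–O1 bond next to the electron-rich ring B and so erode the C2 configuration. The fallback sets out from 21 and avoids protic acid. Me3SiOTf with 2,2'-bipyridyl (CH2Cl2, 0 °C) should exchange the four aryl MOM ethers for trimethylsilyl ethers to give (2S)-2-[2,4-bis(trimethylsilyloxy)-5-(2-methylbut-3-en-2-yl)phenyl]-5,7-bis(trimethylsilyloxy)-8-(3-methylbut-2-en-1-yl)-2,3-dihydro-4H-chromen-4-one F6. Hydrolysis with water/methanol at neutral pH then returns the route at 22.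

**Further compounds**

F1 | step 14 | methyl (3S)-3-[2,4-bis(methoxymethoxy)-5-(2-methylbut-3-en-2-yl)phenyl]-3-(methylsulfonyloxy)propanoate | COC(=O)C[C@H](OS(C)(=O)=O)c1cc(C(C)(C)C=C)c(OCOC)cc1OCOC
F2 | step 14 | methyl (E)-3-[2,4-bis(methoxymethoxy)-5-(2-methylbut-3-en-2-yl)phenyl]prop-2-enoate | COC(=O)/C=C/c1cc(C(C)(C)C=C)c(OCOC)cc1OCOC
F3 | step 14 | (E)-3-[2,4-bis(methoxymethoxy)-5-(2-methylbut-3-en-2-yl)phenyl]prop-2-enoic acid | OC(=O)/C=C/c1cc(C(C)(C)C=C)c(OCOC)cc1OCOC
F4 | step 14 | (E)-3-[2,4-bis(methoxymethoxy)-5-(2-methylbut-3-en-2-yl)phenyl]-1-[2-hydroxy-4,6-bis(methoxymethoxy)-3-(3-methylbut-2-en-1-yl)phenyl]prop-2-en-1-one | C=CC(C)(C)c1cc(/C=C/C(=O)c2c(O)c(CC=C(C)C)c(OCOC)cc2OCOC)c(OCOC)cc1OCOC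
F5 | step 14 | rac-2-[2,4-bis(methoxymethoxy)-5-(2-methylbut-3-en-2-yl)phenyl]-5,7-bis(methoxymethoxy)-8-(3-methylbut-2-en-1-yl)-2,3-dihydro-4H-chromen-4-one | C=CC(C)(C)c1cc(C2CC(=O)c3c(OCOC)cc(OCOC)c(CC=C(C)C)c3O2)c(OCOC)cc1OCOC
F0 | step 9 | none | none
F6 | step 15 | (2S)-2-[2,4-bis(trimethylsilyloxy)-5-(2-methylbut-3-en-2-yl)phenyl]-5,7-bis(trimethylsilyloxy)-8-(3-methylbut-2-en-1-yl)-2,3-dihydro-4H-chromen-4-one | C=CC(C)(C)c1cc([C@@H]2CC(=O)c3c(O[Si](C)(C)C)cc(O[Si](C)(C)C)c(CC=C(C)C)c3O2)c(O[Si](C)(C)C)cc1O[Si](C)(C)C
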